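(The runs stem from a simulated flask with made-up constants; the scatter is artificial.)

Alpha carries 1.63 times the coupling partner of eta, yet at 30.0 h alpha holds 9.0% mono adduct against eta's 10.3%.

common to all: solid substrate 0.20 M
- eta: coupling partner 0.19 M; run made earlier
- alpha: coupling partner 0.31 M; run made earlier
- Wednesday's: coupling partner 0.400 M; time 40 h
- Thursday's: coupling partner 0.200 M; time 40 h

- eta (time / h: mono adduct / %, bis adduct / %): 8.00: 3.8, 1.1; 15.0: 5.9, 2.4; 20.0: 8.0, 3.9; 30.0: 10.3, 3.7
- alpha (time / h: mono adduct / %, bis adduct / %): 8.00: 4.9, 2.0; 15.0: 6.4, 3.1; 20.0: 8.8, 4.3; 30.0: 9.0, 5.2

(scatter of a reading: 0.5 percentage points)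

- solid substrate is a solid; its amount is given per volume of the solution
- at the start none of the solid substrate is in solution

* which of these holds the largest part of the solid substrate at the end of Wednesday's (mono adduct / tris adduct / solid substrate / bis adduct)
* which of these holds the largest part of the solid substrate at the end of Thursday's (mono adduct / tris adduct / solid substrate / bis adduct)
* how much mono adduct is there at the end of Wednesday's, in percent of the solid substrate charged

In the first instants nothing can couple: none of the solid substrate is in solution, and the partner waits. By 8.00 h alpha shows 4.9% mono adduct and 2.0% bis adduct, so substrate has dissolved, coupled and begun to pass on. Later, alpha's mono adduct reads 8.8% at 20.0 h, then 9.0% at 30.0 h, each good to 0.5 percentage points, so these two readings do not tell a slow rise from a level.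

Now I divide one rate by another. I suppose that bis adduct stands near a level late on, which the readings do not prove; then it is made about as fast as it is used, so k_m·M ≈ k_b·D, where M and D are the amounts of mono and bis adduct and k_m and k_b are the first-order constants of the steps out of each. Time drops out. If each step takes one partner, the partner drops out too, leaving ρ = D/M = k_m/k_b, a selectivity factor.

The last two readings give 0.415 in eta and 0.534 in alpha; pooled, the bis-to-mono ratio is 0.474. Bis adduct is the smaller of the two, so by this rule its step out is the faster, and what passes presumably goes on to tris adduct, which no reading shows. I set no figure on tris adduct. For Wednesday's I commit to mono adduct near the mean of alpha's last two readings, 8.90%, and bis adduct at 4.22%.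

The forecast says 10.5% mono adduct, above my figure, and solid substrate on top on Wednesday's and solid substrate on Thursday's: “Most of the substrate thus stays unconverted, largely as solid”.

Wednesday's gives 9.30% mono adduct, and its largest part is tris adduct at 38.1%, where the forecast parts from the flask; Thursday's keeps solid substrate on top at 46.4%. Mono adduct's half-life by its step to bis adduct alone, partner as charged, is 2.0 h, far shorter than the 40 h of the run. Then ρ on Wednesday's mono adduct gives 4.41% bis adduct; the flask holds 4.26%.

    starting material + coupling partner → mono adduct (k = 0.648 /M/h)
    bis adduct → over-reaction product (k = 0.0571 /h)
    coupling partner + bis adduct → tris adduct (k = 1.36 /M/h)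
    coupling partner + mono adduct → bis adduct (k = 0.874 /M/h)
    solid substrate ⇌ starting material, rate k5*(cs5 - [starting material]) while solid is left; crystals form when [starting material] > cs5 (solubility = 42.0 mM, k = 0.167 /h)

In the neighbour with 0.080 M solid substrate, ρ on its 2.80% mono adduct gives 1.33% bis adduct. That flask holds 2.15%, more than ρ gives, with solid substrate at 0% and tris adduct at 80.6%.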